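**Retrosynthetic overview**
- The target is unmasked by a final fluoride desilylation; before that, the p-coumarate is attached to the only free primary alcohol (C9–OH) of a silyl-protected oxolane alcohol by Mitsunobu esterification.
- The oxolane (the only ring of the target) is closed by an intramolecular oxa-Michael (1,6-conjugate, 5-exo-trig) addition of the C9'–OH onto a p-quinone methide made by DDQ oxidation of a p-alkylphenol 1,4-diol.
- That diol comes from LiAlH4 reduction of a trans-α-benzyl-β-substituted γ-butyrolactone, itself made by trans-alkylation of a β-substituted lactone with a vanillin-derived benzylic bromide (sets C8).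
- The β-substituted lactone comes from an Evans syn-aldol of a succinate imide with O-silyl vanillin (sets C7' and C8'), followed by silylation and reductive auxiliary removal with lactonisation.
- Ring order: the temporary γ-lactone first (a template for C8, later opened), then the oxolane last.

Assumption: the SMILES is read as the (2S,3R,4R)-oxolane with an (S)-carbinol; lignan locants are used below (C7 = oxolane C2, C8 = C3, C9 = its CH2O, C8' = C4, C9' = C5, C7' = carbinol carbon).

**Route**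

Step 1
Reactants: 1 vanillin (4-hydroxy-3-methoxybenzaldehyde)
Product: 2 3-methoxy-4-[(triisopropylsilyl)oxy]benzaldehyde
Conditions: TIPSCl, imidazole, DMF, 0 °C → rt
Reagents that add atoms: triisopropylsilyl chloride, CC(C)[Si](Cl)(C(C)C)C(C)C
Why: Phenol O-silylation, the TIPS aryl ether being chosen because it survives the hydride and amide-base steps that follow.

Step 2
Reactants: 3 4-tert-butoxy-4-oxobutanoic acid (mono-tert-butyl succinate); 4 (4S)-4-benzyl-1,3-oxazolidin-2-one
Product: 6 tert-butyl 4-[(4S)-4-benzyl-2-oxo-1,3-oxazolidin-3-yl]-4-oxobutanoate, via mixed anhydride 5 (not isolated)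
Conditions: PivCl, Et3N, THF, −20 °C; then 4, LiCl, −20 °C → rt
Reagents that add atoms: none
Why: N-acylation of the oxazolidinone through the mixed pivalic anhydride, which is attacked at its less hindered succinyl carbonyl (LiCl-promoted acyl transfer).

Step 3
Reactants: 6 tert-butyl 4-[(4S)-4-benzyl-2-oxo-1,3-oxazolidin-3-yl]-4-oxobutanoate; 2 3-methoxy-4-[(triisopropylsilyl)oxy]benzaldehyde
Product: 8 tert-butyl (3S)-4-[(4S)-4-benzyl-2-oxo-1,3-oxazolidin-3-yl]-3-[(S)-hydroxy{3-methoxy-4-[(triisopropylsilyl)oxy]phenyl}methyl]-4-oxobutanoate, via boron enolate 7 (not isolated)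
Conditions: Bu2BOTf, i-Pr2NEt, CH2Cl2, 0 °C; then 2, −78 → 0 °C; then pH 7 buffer (NaH2PO4/Na2HPO4), MeOH, 30% H2O2, 0 °C
Reagents that add atoms: none
Why: Evans syn-aldol in which the Z-dibutylboron enolate of the imide (not of the tert-butyl ester) reacts through a chair Zimmerman–Traxler transition state on the face opposite the auxiliary benzyl group, setting C7' (S) and C8' (S as named here, the R centre of the target once C9' is reduced) in a syn relationship.

Step 4
Reactants: 8 the syn-aldol adduct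
Product: 9 tert-butyl (3S)-4-[(4S)-4-benzyl-2-oxo-1,3-oxazolidin-3-yl]-3-[(S)-[(tert-butyldimethylsilyl)oxy]{3-methoxy-4-[(triisopropylsilyl)oxy]phenyl}methyl]-4-oxobutanoate
Conditions: TBSOTf, 2,6-lutidine, CH2Cl2, −78 → 0 °C
Reagents that add atoms: tert-butyldimethylsilyl trifluoromethanesulfonate, CC(C)(C)[Si](C)(C)OS(=O)(=O)C(F)(F)F
Why: Silyl triflate silylation of the hindered benzylic aldol hydroxyl under non-nucleophilic conditions avoids retro-aldol and masks O7' so that it can neither lactonise nor compete in the later ring closure.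

Step 5
Reactants: 9 the silylated aldol imide
Product: 11 (4R)-4-[(S)-[(tert-butyldimethylsilyl)oxy]{3-methoxy-4-[(triisopropylsilyl)oxy]phenyl}methyl]oxolan-2-one, via hydroxy ester 10 (not isolated)
Conditions: LiBH4, H2O (1 equiv), Et2O, 0 °C; aqueous work-up, then CSA (10 mol %), PhMe, 40 °C
Reagents that add atoms: none
Why: Hydride reduction cleaves the N-acyl oxazolidinone to the primary C9' alcohol without touching the tert-butyl ester, and acid-catalysed intramolecular transesterification (lactonisation) then closes the temporary γ-lactone with loss of tert-butanol, no stereocentre being involved.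

Step 6
Reactants: 1 vanillin
Product: 12 4-formyl-2-methoxyphenyl 2,2-dimethylpropanoate (O-pivaloylvanillin)
Conditions: PivCl, Et3N, DMAP (cat.), CH2Cl2, 0 °C → rt
Reagents that add atoms: pivaloyl chloride, CC(C)(C)C(Cl)=O
Why: DMAP-catalysed phenol O-acylation gives a hindered aryl ester that tolerates the next steps and is later removed by the same hydride that opens the lactone.

Step 7
Reactants: 12 O-pivaloylvanillin
Product: 13 4-(hydroxymethyl)-2-methoxyphenyl 2,2-dimethylpropanoate
Conditions: NaBH4, THF/MeOH, 0 °C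
Reagents that add atoms: none
Why: Chemoselective borohydride reduction of the aldehyde, the hindered aryl pivalate being untouched at 0 °C.

Step 8
Reactants: 13 the benzylic alcohol
Product: 14 4-(bromomethyl)-2-methoxyphenyl 2,2-dimethylpropanoate
Conditions: PBr3, Et2O, 0 °C
Reagents that add atoms: phosphorus tribromide, BrP(Br)Br
Why: Bromination of the benzylic alcohol through its phosphite ester (SN2 displacement by bromide).

Step 9
Reactants: 11 the β-substituted γ-lactone; 14 4-(bromomethyl)-2-methoxyphenyl 2,2-dimethylpropanoate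
Product: 16 2-methoxy-4-{[(3R,4R)-4-[(S)-[(tert-butyldimethylsilyl)oxy]{3-methoxy-4-[(triisopropylsilyl)oxy]phenyl}methyl]-2-oxooxolan-3-yl]methyl}phenyl 2,2-dimethylpropanoate, via lithium enolate 15 (not isolated)
Conditions: LiN(SiMe3)2 (1.05 equiv), THF, −78 °C; then 14, DMPU, −78 → −40 °C
Reagents that add atoms: none
Why: Lactone enolate alkylation with a reactive benzylic bromide occurs on the face anti to the bulky C4 substituent, setting C8 (3R) trans to C8', and at −78 °C it outruns acyl transfer from the hindered pivalate.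

Step 10
Reactants: 16 the trans-α-benzyl lactone
Product: 17 (2R,3R)-2-[(S)-[(tert-butyldimethylsilyl)oxy]{3-methoxy-4-[(triisopropylsilyl)oxy]phenyl}methyl]-3-(4-hydroxy-3-methoxybenzyl)butane-1,4-diol
Conditions: LiAlH4, THF, 0 °C → rt; aq. KNaC4H4O6 work-up
Reagents that add atoms: none
Why: LiAlH4 ester reduction opens the lactone to the 1,4-diol and cleaves the aryl pivalate to the free phenol in one operation, leaving the silyl ethers and all stereocentres intact.

Step 11
Reactants: 17 the phenolic 1,4-diol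
Product: 19 [(2S,3R,4R)-4-[(S)-[(tert-butyldimethylsilyl)oxy]{3-methoxy-4-[(triisopropylsilyl)oxy]phenyl}methyl]-2-(4-hydroxy-3-methoxyphenyl)oxolan-3-yl]methanol, via quinone methide 18 (not isolated)
Conditions: DDQ (1.05 equiv), CH2Cl2, 0 °C → rt
Reagents that add atoms: none
Why: DDQ dehydrogenates the free p-alkylphenol (the silylated aryl ring is inert) to the p-quinone methide, and the C9' hydroxyl closes the oxolane by intramolecular oxa-Michael (1,6-conjugate, 5-exo-trig) addition with rearomatisation, the aryl group ending trans to the C8 substituent (new C7, S) because the all-cis transition state is far more strained, while O9 could only form a four-membered ring and O7' is silylated.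

Step 12
Reactants: 20 p-coumaric acid ((2E)-3-(4-hydroxyphenyl)prop-2-enoic acid)
Product: 22 (2E)-3-{4-[(tert-butyldimethylsilyl)oxy]phenyl}prop-2-enoic acid, via bis-silyl derivative 21 (not isolated)
Conditions: TBSCl (2.3 equiv), imidazole, DMF, rt; then AcOH/THF/H2O, rt
Reagents that add atoms: tert-butyldimethylsilyl chloride, CC(C)(C)[Si](C)(C)Cl
Why: Silylation of both the phenol and the acid followed by mild aqueous-acid hydrolysis of the labile silyl ester leaves only the aryl silyl ether.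

Step 13
Reactants: 19 the oxolane alcohol; 22 (2E)-3-{4-[(tert-butyldimethylsilyl)oxy]phenyl}prop-2-enoic acid
Product: 23 [(2S,3R,4R)-4-[(S)-[(tert-butyldimethylsilyl)oxy]{3-methoxy-4-[(triisopropylsilyl)oxy]phenyl}methyl]-2-(4-hydroxy-3-methoxyphenyl)oxolan-3-yl]methyl (2E)-3-{4-[(tert-butyldimethylsilyl)oxy]phenyl}prop-2-enoate
Conditions: PPh3, DIAD, THF, 0 °C → rt
Reagents that add atoms: none
Why: Mitsunobu esterification activates only the primary C9 alcohol (O7' is silylated), and the carboxylate, far more acidic than the guaiacyl phenol, is the nucleophile, so the ester forms without phenol protection and by substitution at a CH2 that touches no stereocentre.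

Step 14
Reactants: 23 the tris-silylated ester
Product: 24 [(2S,3R,4R)-2-(4-hydroxy-3-methoxyphenyl)-4-[(S)-hydroxy(4-hydroxy-3-methoxyphenyl)methyl]oxolan-3-yl]methyl (2E)-3-(4-hydroxyphenyl)prop-2-enoate (target, CNP0330050.2)
Conditions: Bu4NF, AcOH, THF, 0 °C → rt
Reagents that add atoms: none
Why: Fluoride desilylation buffered with AcOH removes the two aryl silyl ethers and the benzylic TBS ether without hydrolysing or migrating the cinnamate ester or epimerising the benzylic centres.

**Compound list**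
1 | vanillin | COc1cc(C=O)ccc1O | starting material
2 | 3-methoxy-4-[(triisopropylsilyl)oxy]benzaldehyde | COc1cc(C=O)ccc1O[Si](C(C)C)(C(C)C)C(C)C | intermediate
3 | 4-tert-butoxy-4-oxobutanoic acid | CC(C)(C)OC(=O)CCC(=O)O | starting material
4 | (4S)-4-benzyl-1,3-oxazolidin-2-one | O=C1N[C@@H](Cc2ccccc2)CO1 | starting material
5 | 4-tert-butoxy-4-oxobutanoic pivalic anhydride (not isolated) | CC(C)(C)OC(=O)CCC(=O)OC(=O)C(C)(C)C | intermediate
6 | tert-butyl 4-[(4S)-4-benzyl-2-oxo-1,3-oxazolidin-3-yl]-4-oxobutanoate | CC(C)(C)OC(=O)CCC(=O)N1[C@@H](Cc2ccccc2)COC1=O | intermediate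
7 | (Z)-dibutylboron enolate of 6 (not isolated) | CCCCB(CCCC)O/C(=C\CC(=O)OC(C)(C)C)N1[C@@H](Cc2ccccc2)COC1=O | intermediate
8 | tert-butyl (3S)-4-[(4S)-4-benzyl-2-oxo-1,3-oxazolidin-3-yl]-3-[(S)-hydroxy{3-methoxy-4-[(triisopropylsilyl)oxy]phenyl}methyl]-4-oxobutanoate | COc1cc([C@@H](O)[C@@H](C(=O)N2[C@@H](Cc3ccccc3)COC2=O)CC(=O)OC(C)(C)C)ccc1O[Si](C(C)C)(C(C)C)C(C)C | intermediate
9 | TBS ether of 8 (3S, carbinol S) | COc1cc([C@@H](O[Si](C)(C)C(C)(C)C)[C@@H](C(=O)N2[C@@H](Cc3ccccc3)COC2=O)CC(=O)OC(C)(C)C)ccc1O[Si](C(C)C)(C(C)C)C(C)C | intermediate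
10 | tert-butyl (3R,4S)-4-[(tert-butyldimethylsilyl)oxy]-3-(hydroxymethyl)-4-{3-methoxy-4-[(triisopropylsilyl)oxy]phenyl}butanoate (not isolated) | COc1cc([C@@H](O[Si](C)(C)C(C)(C)C)[C@@H](CO)CC(=O)OC(C)(C)C)ccc1O[Si](C(C)C)(C(C)C)C(C)C | intermediate
11 | (4R)-4-[(S)-[(tert-butyldimethylsilyl)oxy]{3-methoxy-4-[(triisopropylsilyl)oxy]phenyl}methyl]oxolan-2-one | COc1cc([C@@H](O[Si](C)(C)C(C)(C)C)[C@H]2COC(=O)C2)ccc1O[Si](C(C)C)(C(C)C)C(C)C | intermediate
12 | 4-formyl-2-methoxyphenyl 2,2-dimethylpropanoate | COc1cc(C=O)ccc1OC(=O)C(C)(C)C | intermediate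
13 | 4-(hydroxymethyl)-2-methoxyphenyl 2,2-dimethylpropanoate | COc1cc(CO)ccc1OC(=O)C(C)(C)C | intermediate
14 | 4-(bromomethyl)-2-methoxyphenyl 2,2-dimethylpropanoate | COc1cc(CBr)ccc1OC(=O)C(C)(C)C | intermediate
15 | lithium enolate of lactone 11 (not isolated) | COc1cc([C@@H](O[Si](C)(C)C(C)(C)C)[C@H]2COC(O[Li])=C2)ccc1O[Si](C(C)C)(C(C)C)C(C)C | intermediate
16 | (3R,4R)-trans lactone: 2-methoxy-4-{[(3R,4R)-4-[(S)-(TBS-oxy){3-methoxy-4-(TIPS-oxy)phenyl}methyl]-2-oxooxolan-3-yl]methyl}phenyl pivalate | COc1cc([C@@H](O[Si](C)(C)C(C)(C)C)[C@H]2COC(=O)[C@@H]2Cc3ccc(OC(=O)C(C)(C)C)c(OC)c3)ccc1O[Si](C(C)C)(C(C)C)C(C)C | intermediate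
17 | (2R,3R)-2-[(S)-(TBS-oxy){3-methoxy-4-(TIPS-oxy)phenyl}methyl]-3-(4-hydroxy-3-methoxybenzyl)butane-1,4-diol | COc1cc([C@@H](O[Si](C)(C)C(C)(C)C)[C@@H](CO)[C@H](CO)Cc3ccc(O)c(OC)c3)ccc1O[Si](C(C)C)(C(C)C)C(C)C | intermediate
18 | p-quinone methide of 17 at C7 (exocyclic C=C geometry undefined; not isolated) | COc1cc([C@@H](O[Si](C)(C)C(C)(C)C)[C@@H](CO)[C@H](CO)C=C3C=CC(=O)C(OC)=C3)ccc1O[Si](C(C)C)(C(C)C)C(C)C | intermediate
19 | [(2S,3R,4R)-4-[(S)-(TBS-oxy){3-methoxy-4-(TIPS-oxy)phenyl}methyl]-2-(4-hydroxy-3-methoxyphenyl)oxolan-3-yl]methanol | COc1cc([C@@H](O[Si](C)(C)C(C)(C)C)[C@H]2CO[C@H](c3ccc(O)c(OC)c3)[C@H]2CO)ccc1O[Si](C(C)C)(C(C)C)C(C)C | intermediate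
20 | p-coumaric acid | OC(=O)/C=C/c1ccc(O)cc1 | starting material
21 | tert-butyldimethylsilyl (2E)-3-{4-[(tert-butyldimethylsilyl)oxy]phenyl}prop-2-enoate (not isolated) | CC(C)(C)[Si](C)(C)OC(=O)/C=C/c1ccc(O[Si](C)(C)C(C)(C)C)cc1 | intermediate
22 | (2E)-3-{4-[(tert-butyldimethylsilyl)oxy]phenyl}prop-2-enoic acid | OC(=O)/C=C/c1ccc(O[Si](C)(C)C(C)(C)C)cc1 | intermediate
23 | tris-silylated ester: [(2S,3R,4R)-4-[(S)-(TBS-oxy){3-methoxy-4-(TIPS-oxy)phenyl}methyl]-2-(4-hydroxy-3-methoxyphenyl)oxolan-3-yl]methyl (2E)-3-{4-(TBS-oxy)phenyl}prop-2-enoate | COc1cc([C@@H](O[Si](C)(C)C(C)(C)C)[C@H]2CO[C@H](c3ccc(O)c(OC)c3)[C@H]2COC(=O)/C=C/c2ccc(O[Si](C)(C)C(C)(C)C)cc2)ccc1O[Si](C(C)C)(C(C)C)C(C)C | intermediate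
24 | [(2S,3R,4R)-2-(4-hydroxy-3-methoxyphenyl)-4-[(S)-hydroxy(4-hydroxy-3-methoxyphenyl)methyl]oxolan-3-yl]methyl (2E)-3-(4-hydroxyphenyl)prop-2-enoate | COc1cc([C@@H](O)[C@H]2CO[C@H](c3ccc(O)c(OC)c3)[C@H]2COC(=O)/C=C/c2ccc(O)cc2)ccc1O | target

**Step count and risks**

Total step count: 14. Longest linear sequence: 9 steps (steps 2, 3, 4, 5, 9, 10, 11, 13, 14; equally long from vanillin through step 1). Steps 6–8 (bromide 14) and step 12 (acid 22) are side branches, so the longest line is 9 of 14 steps.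

Three steps most likely to fail:

1. Step 11 (DDQ oxidation and quinone methide ring closure). Over-oxidation of the product phenol, tautomerisation of the quinone methide to a styrene, or aryl capture to a cyclolignan could compete. The fallback makes the same quinone methide without an oxidant. It sets out from lactone 11: its lithium enolate (LiN(SiMe3)2, THF, −78 °C) is added to aldehyde 12 to give the trans aldol adduct 4-{hydroxy[(3S,4R)-4-[(S)-(TBS-oxy){3-methoxy-4-(TIPS-oxy)phenyl}methyl]-2-oxooxolan-3-yl]methyl}-2-methoxyphenyl pivalate F1 (carbinol epimers, both usable). LiAlH4 in THF at 0 °C then opens the lactone and removes the pivalate to give the phenolic triol F2. Treating the phenolic triol F2 with PPTS (cat.) in CH2Cl2 at 0 °C → rt dehydrates the p-hydroxybenzylic alcohol to quinone methide 18, which closes as before. The fallback comes back to the route at 19.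

2. Step 9 (enolate alkylation with the pivalate-bearing bromide). The enolate or excess amide base may attack the aryl ester. The fallback replaces the acyl protecting group by an allyl ether, which has no electrophilic site and is removed separately. It sets out from lactone 11 and vanillin 1. Vanillin is O-allylated (allyl bromide, K2CO3, DMF) to 4-(allyloxy)-3-methoxybenzaldehyde F3, reduced (NaBH4, MeOH, 0 °C) to [4-(allyloxy)-3-methoxyphenyl]methanol F4, and brominated (PBr3, Et2O, 0 °C) to 1-(allyloxy)-4-(bromomethyl)-2-methoxybenzene F5. The enolate of 11 (LiN(SiMe3)2, THF, −78 °C) is alkylated with F5 to the trans allyl-protected lactone F6, and LiAlH4 gives the allyl ether diol F7. Deallylation with Pd(PPh3)4 (zerovalent palladium, catalytic) and morpholine in THF at rt then brings the fallback back to the route at 17.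

3. Step 13 (Mitsunobu esterification beside a free phenol). Phenol O-alkylation or sluggish reaction at the β-branched primary alcohol could lower the yield. The fallback acylates exhaustively and then cleaves the aryl ester selectively. It sets out from 19, which is acylated on both the primary alcohol and the phenol with acid 22 (2.5 equiv, EDC·HCl, DMAP, CH2Cl2, rt) to give the bis-cinnamate F8. Pyrrolidine (1.1 equiv, THF, 0 °C) then aminolyses only the much more reactive aryl ester, and the fallback comes back to the route at 23.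

**Further compounds**
F1 | step 11 | 4-{hydroxy[(3S,4R)-4-[(S)-[(tert-butyldimethylsilyl)oxy]{3-methoxy-4-[(triisopropylsilyl)oxy]phenyl}methyl]-2-oxooxolan-3-yl]methyl}-2-methoxyphenyl 2,2-dimethylpropanoate (carbinol epimers) | COc1cc([C@@H](O[Si](C)(C)C(C)(C)C)[C@H]2COC(=O)[C@@H]2C(O)c3ccc(OC(=O)C(C)(C)C)c(OC)c3)ccc1O[Si](C(C)C)(C(C)C)C(C)C
F2 | step 11 | (2R,3R)-2-[(S)-[(tert-butyldimethylsilyl)oxy]{3-methoxy-4-[(triisopropylsilyl)oxy]phenyl}methyl]-3-[hydroxy(4-hydroxy-3-methoxyphenyl)methyl]butane-1,4-diol (carbinol epimers) | COc1cc([C@@H](O[Si](C)(C)C(C)(C)C)[C@@H](CO)[C@H](CO)C(O)c3ccc(O)c(OC)c3)ccc1O[Si](C(C)C)(C(C)C)C(C)C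
F3 | step 9 | 4-(allyloxy)-3-methoxybenzaldehyde | COc1cc(C=O)ccc1OCC=C
F4 | step 9 | [4-(allyloxy)-3-methoxyphenyl]methanol | COc1cc(CO)ccc1OCC=C
F5 | step 9 | 1-(allyloxy)-4-(bromomethyl)-2-methoxybenzene | COc1cc(CBr)ccc1OCC=C
F6 | step 9 | (3R,4R)-3-[4-(allyloxy)-3-methoxybenzyl]-4-[(S)-[(tert-butyldimethylsilyl)oxy]{3-methoxy-4-[(triisopropylsilyl)oxy]phenyl}methyl]oxolan-2-one | COc1cc([C@@H](O[Si](C)(C)C(C)(C)C)[C@H]2COC(=O)[C@@H]2Cc3ccc(OCC=C)c(OC)c3)ccc1O[Si](C(C)C)(C(C)C)C(C)C
F7 | step 9 | (2R,3R)-2-[4-(allyloxy)-3-methoxybenzyl]-3-[(S)-[(tert-butyldimethylsilyl)oxy]{3-methoxy-4-[(triisopropylsilyl)oxy]phenyl}methyl]butane-1,4-diol | COc1cc([C@@H](O[Si](C)(C)C(C)(C)C)[C@@H](CO)[C@H](CO)Cc3ccc(OCC=C)c(OC)c3)ccc1O[Si](C(C)C)(C(C)C)C(C)C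
F8 | step 13 | bis-cinnamate of 19: 4-[(2S,3R,4R)-3-{[(2E)-3-{4-(TBS-oxy)phenyl}prop-2-enoyl]oxymethyl}-4-[(S)-(TBS-oxy){3-methoxy-4-(TIPS-oxy)phenyl}methyl]oxolan-2-yl]-2-methoxyphenyl (2E)-3-{4-(TBS-oxy)phenyl}prop-2-enoate | COc1cc([C@@H](O[Si](C)(C)C(C)(C)C)[C@H]2CO[C@H](c3ccc(OC(=O)/C=C/c4ccc(O[Si](C)(C)C(C)(C)C)cc4)c(OC)c3)[C@H]2COC(=O)/C=C/c2ccc(O[Si](C)(C)C(C)(C)C)cc2)ccc1O[Si](C(C)C)(C(C)C)C(C)C
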